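Moles of catalyst lost per mole of product are the unit I reckon this flask in, as one counts terminations per propagation step in a chain.

    catalyst intermediate A ⇌ catalyst intermediate B (K1 = 75, k1 = 33 s⁻¹)
    starting material + free catalyst ⇌ catalyst intermediate A (K2 = 1.1 L mol⁻¹, k2 = 12 L mol⁻¹ s⁻¹)
    free catalyst → spent catalyst (k3 = 0.024 s⁻¹)
    catalyst intermediate B → free catalyst + product (k4 = 0.37 s⁻¹)

starting material 0.40 M; free catalyst 2.9 mol%

* the form that holds most of the catalyst when 50% of the starting material are converted (free catalyst / spent catalyst / catalyst intermediate B / catalyst intermediate A)
* its share of the catalyst then
* factor on the rate of making product when 50% of the starting material are converted if free catalyst is charged twice over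
* factor on the rate when 50% of the starting material are converted if free catalyst is charged at 15 mol% instead

Free catalyst meets starting material at 4.80 s⁻¹ as charged and dies at 0.024 s⁻¹, so I hold the working round at steady state and compute the leak as a correction to it. With back rates of 0.440 s⁻¹ and 10.9 s⁻¹, the steady state gives [catalyst intermediate A]/[catalyst intermediate B] = 0.0245. The leak per product, k₃[free catalyst]/(k₄[catalyst intermediate B]), then comes to a concentration divided by [starting material]. I call that concentration the leak constant, 0.00345 M, and no loading stands in it.

Two extreme versions of this flask bracket the spent catalyst at 50% conversion. If the whole conversion ran at [starting material] as charged, 0.00172 M would be spent, and if it ran at the 0.200 M reached at that conversion, 0.00345 M. The real flask passes from one concentration to the other, so it lies between them, and integrating gives the leak constant times the logarithm of their ratio, 0.00239 M. The charge is 0.0116 M. At 0.200 M the ratio [free catalyst]/[catalyst intermediate B] is 0.266, so catalyst intermediate B, the resting state, holds 77.5% of the working catalyst, which is 61.5% of the charge. Taking the same 0.00239 M off each charge, the rate rises by a factor of 2.26 on doubling and of 6.25 at 15 mol%.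

The forecast gives catalyst intermediate B at 61.6% and factors of 2.26 and 6.3, the last above mine by a lag correction of its own, on the ground that deactivation per turnover is “independent of catalyst loading”.

The simulated flask has catalyst intermediate B at 61.8%, with 20.5% of the catalyst spent, and factors of 2.26 and 6.29. At 33.7 s free catalyst goes on to catalyst intermediate A 140 times as fast as it goes to spent catalyst, forward step alone, while catalyst intermediate B falls back 1.2 times faster than it goes on. Carried to the end of this flask, the leak constant of 0.00345 M gives a reckoned 3.47% of the starting material left when the charge is spent, and at 800 s the flask holds 3.55%, with spent catalyst at >99.9%. In the flask at 15 mol%, at the same conversion, the same 0.00239 M spent gives catalyst intermediate B a reckoned 74.4% of the catalyst, and that flask holds 75.2%.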